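**Plan**

Lanaroflavone is two apigenin units joined by a diaryl ether from C4' of unit 1 (rings A, C, B) to C8 of unit 2 (rings D, E, F). It has no stereocentre, so no stereochemistry has to be set.
Enabling feature: ring A of unit 1 carries oxygens on C5, C7 and C8a and the acyl carbon C4 on C4a. It is an acylphloroglucinol, the pattern a poly-β-carbonyl chain gives when it folds by Claisen condensation.
Retrosynthetic cuts: in unit 2, O1–C2 of ring E, C2–C3 (aroylation) and C4–C4a (Friedel–Crafts acetylation of ring D). In unit 1, O1–C2 of ring C, C4a–C5 of ring A (Claisen), and C2–C3 and C4–C4a (two polyanion acylations of 4-hydroxy-6-methylpyran-2-one). Last, the ether O–C4' bond (SNAr).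
Forward order: ether, nine-carbon chain on the pyranone, ring A, ring C, acetyl on ring D with ortho ether cleavage, 1,3-diketone, ring E, cleavage of the methyl ethers.

Key step: step 4

Remark: the polycarbonyl compounds are drawn as keto forms although they are largely enolised, and the lithium, potassium and magnesium salts (enolates, phenoxides) through which they react are treated as forms of the numbered compounds.

**Route**

Step 1
Reactants: 1 2,4,6-trimethoxyphenol; 2 methyl 4-fluorobenzoate
Product: 3 methyl 4-(2,4,6-trimethoxyphenoxy)benzoate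
Conditions: K2CO3, DMSO, 120 °C, N2
Reagents that add atoms: none
Why: Nucleophilic aromatic substitution (SNAr), in which the para ester stabilises the Meisenheimer adduct formed by the electron-rich phenoxide of 1 and fluoride leaves in the elimination.

Step 2
Reactants: 4 4-hydroxy-6-methylpyran-2-one
Product: 5 4-hydroxy-6-(2-oxopropyl)pyran-2-one
Conditions: LiN(iPr)2 (2.2 equiv), THF, −78 to −20 °C; MeC(O)N(OMe)Me, −78 to 0 °C; aq. HCl
Reagents that add atoms: N-methoxy-N-methylacetamide, CC(=O)N(C)OC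
Why: Weinreb ketone synthesis on the dilithium salt of 4, which reacts at its 6-methyl carbanion (the last-formed, most basic site), while the chelated tetrahedral adduct holds the ketone back until work-up and so prevents proton quenching and double addition.

Step 3
Reactants: 5 4-hydroxy-6-(2-oxopropyl)pyran-2-one; 3 methyl 4-(2,4,6-trimethoxyphenoxy)benzoate
Product: 6 4-hydroxy-6-[2,4-dioxo-4-[4-(2,4,6-trimethoxyphenoxy)phenyl]butyl]pyran-2-one
Conditions: 5 (2 equiv), LiN(iPr)2 (6.2 equiv), THF, −78 to 0 °C; 3 (1 equiv), 0 °C to rt; aq. HCl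
Reagents that add atoms: none
Why: Claisen-type acylation of a β-dicarbonyl polyanion, in which the trilithium salt of 5 attacks the non-enolisable ester 3 through its terminal methyl carbanion (the least stabilised site) and the second equivalent of trianion takes up the acidic proton of the new 1,3-diketone.

Step 4
Reactants: 6 4-hydroxy-6-[2,4-dioxo-4-[4-(2,4,6-trimethoxyphenoxy)phenyl]butyl]pyran-2-one
Product: 8 1-(2,4,6-trihydroxyphenyl)-3-[4-(2,4,6-trimethoxyphenoxy)phenyl]propane-1,3-dione, via open-chain tetraoxo ester 7 (not isolated)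
Conditions: Mg(OMe)2 (10 equiv), MeOH, reflux, argon; then cold 1 M HCl
Reagents that add atoms: none
Why: Methoxide should open the lactone of 6 at its carboxyl carbon to the methyl ester 7 of the 3,5,7,9-tetraoxo chain, held as a magnesium polyenolate. The carbanion at chain carbon 6, flanked by the C5 and C7 carbonyls, then adds to the ester carbonyl C1 and methoxide leaves, which forms the C4a–C5 bond of unit 1, and enolisation of the cyclohexanetrione gives the aromatic 2,4,6-trihydroxyphenyl ring A. The closest known reaction type is the biomimetic Claisen (Dieckmann-type) cyclisation of 3,5,7-triketo esters and of their 4-hydroxy-2-pyranone forms to acylphloroglucinols with Mg(OMe)2, of which the longer aryl-terminated chain is a close extension. Ring A closes in a 6-exo-trig mode, the enolate carbon C6 attacking the ester carbonyl that lies outside the forming ring. No stereocentre is formed. The step needs Claisen folding (C6 onto C1) to win over the aldol foldings (C2 onto C7, C8 onto C3, C4 onto C9) that lead to resorcinol-type products, and chelation by divalent magnesium should secure this by keeping every ketone carbonyl enolised and poorly electrophilic so that the ester carbonyl is the acceptor, while the aryl ether and methoxy groups are inert.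

Step 5
Reactants: 8 1-(2,4,6-trihydroxyphenyl)-3-[4-(2,4,6-trimethoxyphenoxy)phenyl]propane-1,3-dione
Product: 9 5,7-dihydroxy-2-[4-(2,4,6-trimethoxyphenoxy)phenyl]chromen-4-one
Conditions: AcOH, H2SO4 (cat.), 90 °C
Reagents that add atoms: none
Why: Acid-catalysed cyclodehydration of a 2-hydroxyaryl 1,3-diketone (the closing stage of a Baker–Venkataraman flavone synthesis), in which either ortho hydroxyl of the symmetric ring A adds to the aryl ketone and water is lost, so only one flavone can form.

Step 6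
Reactants: 9 5,7-dihydroxy-2-[4-(2,4,6-trimethoxyphenoxy)phenyl]chromen-4-one
Product: 10 5-hydroxy-7-methoxy-2-[4-(2,4,6-trimethoxyphenoxy)phenyl]chromen-4-one
Conditions: MeI (1.1 equiv), K2CO3 (1.2 equiv), acetone, reflux
Reagents that add atoms: iodomethane, CI
Why: Williamson ether synthesis selective for the acidic, unchelated 7-OH, because the 5-OH is locked in a hydrogen bond to the C4 carbonyl and is far less nucleophilic towards one equivalent of MeI.

Step 7
Reactants: 10 5-hydroxy-7-methoxy-2-[4-(2,4,6-trimethoxyphenoxy)phenyl]chromen-4-one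
Product: 12 2-[4-(3-acetyl-2-hydroxy-4,6-dimethoxyphenoxy)phenyl]-5-hydroxy-7-methoxychromen-4-one, via acetyl trimethoxy ketone 11 (not isolated)
Conditions: AlCl3 (5 equiv), AcCl (1.5 equiv), CH2Cl2, 0 °C to rt; then ice-cold dil. HCl
Reagents that add atoms: acetyl chloride, CC(Cl)=O
Why: Friedel–Crafts acetylation at one of the two equivalent free positions of ring D (far more electron-rich than ring B or the aluminium-chelated ring A), followed in the same flask by AlCl3-mediated cleavage of the crowded methoxy group lying between the new acetyl group and the aryloxy group, as in the acetylation of 1,2,3,5-tetramethoxybenzene.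

Step 8
Reactants: 12 2-[4-(3-acetyl-2-hydroxy-4,6-dimethoxyphenoxy)phenyl]-5-hydroxy-7-methoxychromen-4-one; 13 4-methoxybenzoyl chloride
Product: 14 1-[2-hydroxy-3-[4-(5-hydroxy-7-methoxy-4-oxochromen-2-yl)phenoxy]-4,6-dimethoxyphenyl]-3-(4-methoxyphenyl)propane-1,3-dione
Conditions: LiN(SiMe3)2 (4.5 equiv), THF, −78 °C; 13 (1.05 equiv), −78 °C to rt; aq. HCl
Reagents that add atoms: none
Why: Direct C-aroylation of the lithium enolate of a polylithiated 2-hydroxyacetophenone by an acid chloride (a one-flask variant of the Baker–Venkataraman route), with both phenols masked as lithium salts and any O-aroyl ester rearranging to the same diketone under the excess base.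

Step 9
Reactants: 14 1-[2-hydroxy-3-[4-(5-hydroxy-7-methoxy-4-oxochromen-2-yl)phenoxy]-4,6-dimethoxyphenyl]-3-(4-methoxyphenyl)propane-1,3-dione
Product: 15 8-[4-(5-hydroxy-7-methoxy-4-oxochromen-2-yl)phenoxy]-5,7-dimethoxy-2-(4-methoxyphenyl)chromen-4-one
Conditions: AcOH, H2SO4 (cat.), 95 °C
Reagents that add atoms: none
Why: Acid-catalysed cyclodehydration to the flavone, in which the only free hydroxyl ortho to the diketone is the one next to the aryloxy group, so ring E closes on that oxygen and the ether ends up on C8 of unit 2.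

Step 10
Reactants: 15 8-[4-(5-hydroxy-7-methoxy-4-oxochromen-2-yl)phenoxy]-5,7-dimethoxy-2-(4-methoxyphenyl)chromen-4-one
Product: 16 lanaroflavone, 8-[4-(5,7-dihydroxy-4-oxochromen-2-yl)phenoxy]-5,7-dihydroxy-2-(4-hydroxyphenyl)chromen-4-one
Conditions: BBr3 (excess), CH2Cl2, −78 °C to rt; then MeOH, H2O
Reagents that add atoms: none
Why: Lewis-acid cleavage of the four aryl methyl ethers with BBr3 (bromide attacks the methyl group of each boron-complexed ether), which leaves the diaryl ether intact and, at low temperature, avoids the acid-induced Wessely–Moser isomerisation of the 8-aryloxy unit.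

**Compound list**

1 | 2,4,6-trimethoxyphenol | COc1cc(OC)c(O)c(OC)c1 | starting material
2 | methyl 4-fluorobenzoate | COC(=O)c1ccc(F)cc1 | starting material
3 | methyl 4-(2,4,6-trimethoxyphenoxy)benzoate | COC(=O)c1ccc(Oc2c(OC)cc(OC)cc2OC)cc1 | intermediate
4 | 4-hydroxy-6-methylpyran-2-one | Cc1cc(O)cc(=O)o1 | starting material
5 | 4-hydroxy-6-(2-oxopropyl)pyran-2-one | CC(=O)Cc1cc(O)cc(=O)o1 | intermediate
6 | 4-hydroxy-6-[2,4-dioxo-4-[4-(2,4,6-trimethoxyphenoxy)phenyl]butyl]pyran-2-one | O=C(CC(=O)Cc1cc(O)cc(=O)o1)c1ccc(Oc2c(OC)cc(OC)cc2OC)cc1 | intermediate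
7 | methyl 3,5,7,9-tetraoxo-9-[4-(2,4,6-trimethoxyphenoxy)phenyl]nonanoate (magnesium polyenolate, not isolated) | COC(=O)CC(=O)CC(=O)CC(=O)CC(=O)c1ccc(Oc2c(OC)cc(OC)cc2OC)cc1 | intermediate
8 | 1-(2,4,6-trihydroxyphenyl)-3-[4-(2,4,6-trimethoxyphenoxy)phenyl]propane-1,3-dione | O=C(CC(=O)c1c(O)cc(O)cc1O)c1ccc(Oc2c(OC)cc(OC)cc2OC)cc1 | intermediate
9 | 5,7-dihydroxy-2-[4-(2,4,6-trimethoxyphenoxy)phenyl]chromen-4-one | O=c1cc(-c2ccc(Oc3c(OC)cc(OC)cc3OC)cc2)oc2cc(O)cc(O)c12 | intermediate
10 | 5-hydroxy-7-methoxy-2-[4-(2,4,6-trimethoxyphenoxy)phenyl]chromen-4-one | O=c1cc(-c2ccc(Oc3c(OC)cc(OC)cc3OC)cc2)oc2cc(OC)cc(O)c12 | intermediate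
11 | 2-[4-(3-acetyl-2,4,6-trimethoxyphenoxy)phenyl]-5-hydroxy-7-methoxychromen-4-one (not isolated) | O=c1cc(-c2ccc(Oc3c(OC)cc(OC)c(C(C)=O)c3OC)cc2)oc2cc(OC)cc(O)c12 | intermediate
12 | 2-[4-(3-acetyl-2-hydroxy-4,6-dimethoxyphenoxy)phenyl]-5-hydroxy-7-methoxychromen-4-one | O=c1cc(-c2ccc(Oc3c(OC)cc(OC)c(C(C)=O)c3O)cc2)oc2cc(OC)cc(O)c12 | intermediate
13 | 4-methoxybenzoyl chloride | COc1ccc(C(Cl)=O)cc1 | starting material
14 | 1-[2-hydroxy-3-[4-(5-hydroxy-7-methoxy-4-oxochromen-2-yl)phenoxy]-4,6-dimethoxyphenyl]-3-(4-methoxyphenyl)propane-1,3-dione | O=c1cc(-c2ccc(Oc3c(OC)cc(OC)c(C(=O)CC(=O)c4ccc(OC)cc4)c3O)cc2)oc2cc(OC)cc(O)c12 | intermediate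
15 | 8-[4-(5-hydroxy-7-methoxy-4-oxochromen-2-yl)phenoxy]-5,7-dimethoxy-2-(4-methoxyphenyl)chromen-4-one | O=c1cc(-c2ccc(Oc3c(OC)cc(OC)c4c(=O)cc(-c5ccc(OC)cc5)oc34)cc2)oc2cc(OC)cc(O)c12 | intermediate
16 | lanaroflavone, 8-[4-(5,7-dihydroxy-4-oxochromen-2-yl)phenoxy]-5,7-dihydroxy-2-(4-hydroxyphenyl)chromen-4-one | O=c1cc(-c2ccc(Oc3c(O)cc(O)c4c(=O)cc(-c5ccc(O)cc5)oc34)cc2)oc2cc(O)cc(O)c12 | target

**Step count and risks**

Total: 10 steps. Longest linear sequence: 9 steps (steps 1 and 3 to 10 from compounds 1 and 2, or equally steps 2 to 10 from compound 4).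

The three steps most likely to fail, with one fallback each:

Step 4 is the least certain. The polyenolate may fold by aldol instead of Claisen condensation, or the lactone may open too slowly, so that resorcinol-type products form in place of ring A. The fallback gives up the biomimetic closure and takes ring A from the aromatic pool; it sets out from 3 and comes back to the route at 8. Saponification of 3 (LiOH, THF/H2O, then HCl) should give 4-(2,4,6-trimethoxyphenoxy)benzoic acid F1, and SOCl2 with catalytic DMF the acid chloride 4-(2,4,6-trimethoxyphenoxy)benzoyl chloride F2. Commercial 2,4,6-trihydroxyacetophenone, as its tetralithium salt (LiN(SiMe3)2, THF, −78 °C), is then C-aroylated by F2 at the enolate carbon, a Baker–Venkataraman-type acylation that delivers 8 directly.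

Step 3 may stall through incomplete formation of the trianion and proton transfer from the newly formed, more acidic 1,3-diketone to unreacted trianion, and acylation may stray to the internal methylene group. The fallback replaces the Claisen acylation by an aldol addition followed by oxidation; it sets out from 1 and 5 and comes back to the route at 6. SNAr of 1 on 4-fluorobenzaldehyde (K2CO3, DMSO, 100 °C) should give 4-(2,4,6-trimethoxyphenoxy)benzaldehyde F3. The trilithium salt of 5 adds to F3 through its terminal carbanion, and the alkoxide formed does not quench further trianion. The racemic aldol 4-hydroxy-6-[4-hydroxy-2-oxo-4-[4-(2,4,6-trimethoxyphenoxy)phenyl]butyl]pyran-2-one F4 is then oxidised at its benzylic carbinol with IBX (DMSO, rt) to 6.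

Step 7 combines acetylation and ether cleavage on a large chelating substrate. Cleavage may take place at the less hindered ortho methoxy group or at both, and the Lewis acid bound to the 5-hydroxychromenone may slow or misdirect the acetylation. The fallback changes the order of ring construction so that this chemistry is run on the small ester, the closest analogue of 1,2,3,5-tetramethoxybenzene, where the site of cleavage can be proven and a minor isomer removed before the fragments are joined. It sets out from 3 and comes back to the route at 16.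
- AcCl and AlCl3 in CH2Cl2 should convert 3, via methyl 4-(3-acetyl-2,4,6-trimethoxyphenoxy)benzoate F5, into methyl 4-(3-acetyl-2-hydroxy-4,6-dimethoxyphenoxy)benzoate F6.
- C-aroylation with 13 (LiN(SiMe3)2, THF, −78 °C) should give methyl 4-[2-hydroxy-4,6-dimethoxy-3-[3-(4-methoxyphenyl)-3-oxopropanoyl]phenoxy]benzoate F7, and AcOH with catalytic H2SO4 the flavone ester methyl 4-[5,7-dimethoxy-2-(4-methoxyphenyl)-4-oxochromen-8-yl]oxybenzoate F8.
- The trilithium salt of 5 is acylated by F8 as in step 3 to 8-[4-[4-(4-hydroxy-2-oxopyran-6-yl)-3-oxobutanoyl]phenoxy]-5,7-dimethoxy-2-(4-methoxyphenyl)chromen-4-one F9.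
- Mg(OMe)2 in MeOH folds F9, via methyl 9-[4-[5,7-dimethoxy-2-(4-methoxyphenyl)-4-oxochromen-8-yl]oxyphenyl]-3,5,7,9-tetraoxononanoate F10, to 1-[4-[5,7-dimethoxy-2-(4-methoxyphenyl)-4-oxochromen-8-yl]oxyphenyl]-3-(2,4,6-trihydroxyphenyl)propane-1,3-dione F11.
- Acid cyclodehydration closes ring C to 8-[4-(5,7-dihydroxy-4-oxochromen-2-yl)phenoxy]-5,7-dimethoxy-2-(4-methoxyphenyl)chromen-4-one F12, and BBr3 in CH2Cl2 cleaves its three methyl ethers to 16.

**Further compounds**

F1 | step 4 | 4-(2,4,6-trimethoxyphenoxy)benzoic acid | OC(=O)c1ccc(Oc2c(OC)cc(OC)cc2OC)cc1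
F2 | step 4 | 4-(2,4,6-trimethoxyphenoxy)benzoyl chloride | O=C(Cl)c1ccc(Oc2c(OC)cc(OC)cc2OC)cc1
F3 | step 3 | 4-(2,4,6-trimethoxyphenoxy)benzaldehyde | O=Cc1ccc(Oc2c(OC)cc(OC)cc2OC)cc1
F4 | step 3 | 4-hydroxy-6-[4-hydroxy-2-oxo-4-[4-(2,4,6-trimethoxyphenoxy)phenyl]butyl]pyran-2-one (racemic) | OC(CC(=O)Cc1cc(O)cc(=O)o1)c1ccc(Oc2c(OC)cc(OC)cc2OC)cc1
F5 | step 7 | methyl 4-(3-acetyl-2,4,6-trimethoxyphenoxy)benzoate (not isolated) | COC(=O)c1ccc(Oc2c(OC)cc(OC)c(C(C)=O)c2OC)cc1
F6 | step 7 | methyl 4-(3-acetyl-2-hydroxy-4,6-dimethoxyphenoxy)benzoate | COC(=O)c1ccc(Oc2c(OC)cc(OC)c(C(C)=O)c2O)cc1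
F7 | step 7 | methyl 4-[2-hydroxy-4,6-dimethoxy-3-[3-(4-methoxyphenyl)-3-oxopropanoyl]phenoxy]benzoate | COC(=O)c1ccc(Oc2c(OC)cc(OC)c(C(=O)CC(=O)c3ccc(OC)cc3)c2O)cc1
F8 | step 7 | methyl 4-[5,7-dimethoxy-2-(4-methoxyphenyl)-4-oxochromen-8-yl]oxybenzoate | COC(=O)c1ccc(Oc2c(OC)cc(OC)c3c(=O)cc(-c4ccc(OC)cc4)oc23)cc1
F9 | step 7 | 8-[4-[4-(4-hydroxy-2-oxopyran-6-yl)-3-oxobutanoyl]phenoxy]-5,7-dimethoxy-2-(4-methoxyphenyl)chromen-4-one | O=C(CC(=O)Cc1cc(O)cc(=O)o1)c1ccc(Oc2c(OC)cc(OC)c3c(=O)cc(-c4ccc(OC)cc4)oc23)cc1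
F10 | step 7 | methyl 9-[4-[5,7-dimethoxy-2-(4-methoxyphenyl)-4-oxochromen-8-yl]oxyphenyl]-3,5,7,9-tetraoxononanoate (not isolated) | COC(=O)CC(=O)CC(=O)CC(=O)CC(=O)c1ccc(Oc2c(OC)cc(OC)c3c(=O)cc(-c4ccc(OC)cc4)oc23)cc1
F11 | step 7 | 1-[4-[5,7-dimethoxy-2-(4-methoxyphenyl)-4-oxochromen-8-yl]oxyphenyl]-3-(2,4,6-trihydroxyphenyl)propane-1,3-dione | O=C(CC(=O)c1c(O)cc(O)cc1O)c1ccc(Oc2c(OC)cc(OC)c3c(=O)cc(-c4ccc(OC)cc4)oc23)cc1
F12 | step 7 | 8-[4-(5,7-dihydroxy-4-oxochromen-2-yl)phenoxy]-5,7-dimethoxy-2-(4-methoxyphenyl)chromen-4-one | O=c1cc(-c2ccc(Oc3c(OC)cc(OC)c4c(=O)cc(-c5ccc(OC)cc5)oc34)cc2)oc2cc(O)cc(O)c12
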